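## Analysis of the target

The target, (5S,6S,7R,8S)-5,6,7,8-tetrahydroxy-2-[2-(3-hydroxy-4-methoxyphenyl)ethyl]-5,6,7,8-tetrahydro-4H-chromen-4-one, is a 4-pyranone (O1, C2, C3, C4, C4a, C8a) fused through the C4a=C8a bond to a six-membered carbocycle (C4a, C5, C6, C7, C8, C8a), with a two-carbon tether on C2 that ends in an isovanillyl ring. All four stereocentres are the contiguous carbinol carbons C5 to C8: drawn flat, the oxygens on C5, C6 and C8 lie on one face of the carbocycle and the oxygen on C7 on the other, so C5/C6 are cis while C6/C7 and C7/C8 are trans. The C6–C7–C8 triad therefore has the all-threo pattern of C2, C3, C4 of a D-xylo pentose, and C5 adds one erythro relationship to C6. The sensitive sites are the C5 and C8 carbinols, both allylic to the enol-ether double bond C4a=C8a (ionisation, hydrogenolysis, and aromatisation to a chromone once eliminations start), the vinylogous-ester pyranone, and the free phenol beside an aryl methyl ether. The difficulty is to place four oxygenated stereocentres on a ring that is a few eliminations away from a benzene ring and to join it to the pyranone at the fully substituted C4a=C8a bond. The plan rests on C4a: it is the one carbon bonded to both ends, C5 and C8a, of the oxygenated five-carbon segment C5–C6–C7–C8–C8a, and it also carries the pyranone chain C4–C3–C2. Once the pyranone is opened at O1–C2 to a 1,3,5-triketone, C4a becomes the terminal carbon of a polyketide chain, and the carbocycle can be made by attaching that single carbon twice to a pentose-derived unit with an aldehyde at C5 and an acyl group at C8a.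

## Retrosynthetic reasoning

**21 to 20.** The last operation is removal of four benzyl ethers (three on C6, C7, C8 and one on the phenol) by hydrogenolysis. Benzyl is chosen because it survives amide bases, ozonolysis and the acid of the pyranone closure, and because one step then uncovers the whole polyol. The C5 hydroxyl is free from the moment it is created, so no fifth protecting group is needed.

**20 to 19.** The pyranone is cut at O1–C2. In the forward direction the enol oxygen on C8a of the triketone 19 adds to the C2 carbonyl and the ring aromatises by cyclodehydration. This cut exposes the polyketone chain C8a–C4a–C4–C3–C2, in which C4a is an ordinary carbon-acid position, and it loses no carbon.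

**19 to 15 and 9 (key disconnection).** Both ring bonds at C4a are cut, C4a–C5 and C4a–C8a. The cut is made here because the two bonds meet at one carbon, and this leaves two linear pieces: the diketone 15, whose methyl carbon is C4a, and the five-carbon chain 9 with an aldehyde (C5) at one end and an N-methoxy-N-methylamide (C8a) at the other. Forward, the dianion 16 must add to the aldehyde first (via 17) and then, after a further deprotonation at the same carbon, acylate the amide (via 18). The two ends of 9 must stay at different oxidation levels throughout. The tri-O-benzyl xylo chain is meso if its ends are alike, so the absolute configuration of the whole series lies only in which end is the aldehyde. For the same reason, a C5 ketone in 19 would make C5 and C8a equivalent.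

**15 to 12 and 13.** The bond between the benzylic carbon and the diketone methyl is cut. Forward, it is the terminal alkylation of the dianion 14 of 13 by the bromide 12. Compound 12 comes from the aldehyde 10 by reduction to 11 and bromination.

**9 to 7, 6 and 4.** The aldehyde of 9 is carried as a terminal alkene and is released by ozonolysis (via 8) only in the last step before the annulation, so the configurationally fragile α-benzyloxy aldehyde is never stored. The amide of 7 comes from the acid 6, and 6 from the primary alcohol 4 by oxidation (via 5).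

**4 to 3, 2 and 1.** The alkene of 4 is cut back to the lactol 3 (Wittig methylenation). This step tells the two chain ends apart: the anomeric carbon becomes the alkene (later C5), and the carbon that held the ring oxygen is released as the primary alcohol (later C8a). The lactol 3 comes from the glycoside 1 by benzylation to 2 and hydrolysis. C6, C7 and C8 are never touched.

## Alternatives that were turned down

**Alternative 1:** Only C4a–C5 is cut in the ring-forming step, and the carbocycle is taken from a hexose. The gluco-configured enol ether A1 (methyl 2,3,4-tri-O-benzyl-6-deoxy-α-D-xylo-hex-5-enopyranoside) would be treated with catalytic Hg(OCOCF3)2 in aqueous acetone: hydration, ring opening and intramolecular aldol give the hydroxy-cyclohexanone A2.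
- For: the reaction type is established on exactly this substitution pattern, C6–C8 come from the chiral pool, and the new C5 hydroxyl is known to prefer the position cis to the C6 ether. On precedent and on C5 control it is stronger than the chosen route.
- Against: A2 lacks C4, C3, C2 and the aryl chain. They must be attached through an enolate at C4a, and a C4a enolate with an oxygen leaving group on C5 is the species that eliminates to the cyclohexenone. Protection, acylation with a masked 3-oxo-pentanoyl unit and ring closure add several steps, and a mercury salt is needed.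
- Comparison: the chosen route brings all carbons in at once and never forms a C4a carbanion beside anything but a lithium alkoxide.

**Alternative 2:** The ring is cut at C8–C8a. The nitro aldehyde A3 ((2R,3S,4S)-2,3,4-tris(benzyloxy)-6-nitrohexanal, L-arabino series) would be cyclised with catalytic NaOMe in methanol to the nitrocyclohexanol A4.
- For: the conditions are mild, and the reversible nitro-aldol should settle on the diequatorial C8 hydroxyl/C8a nitro arrangement that the target needs at C8. The sugar is cheap. It matches the chosen route in chiral-pool economy.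
- Against: C8a arrives as a nitro carbon and needs a Nef reaction on a β-hydroxy nitro compound, where dehydration to the nitroalkene competes. After that the same C4a acylation problem as in alternative 1 remains, now beside a ketone whose other α-carbon carries a free hydroxyl. The chain extension to A3 also costs steps.
- Comparison: the chosen route creates only one new stereocentre (C5) and installs the pyranone carbons in the same step.

**Alternative 3:** The carbocycle is cut at C5=C6 on an intact pyranone built from kojic acid A5. The diene A6 would be closed with second-generation Grubbs catalyst to the 7,8-dihydrochromone A7, and the C5=C6 alkene then dihydroxylated from the face opposite the C7 ether.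
- For: the pyranone exists from the start, so no polyketone is handled. The cis C5/C6 diol comes from a stereospecific syn-dihydroxylation, which is a stronger answer to the C5 problem than an aldol facial preference.
- Against: C7 and C8 must be made by asymmetric synthesis on a pyranone side chain instead of being bought. The vinyl group on C4a needs a halide or triflate and a cross-coupling. The oxygenation pattern of A5 does not map onto the target without redox corrections. A7 can lose benzyl alcohol to become a fully aromatic chromone.
- Comparison: the sequence is long and linear, whereas the chosen route takes three stereocentres from the chiral pool and is convergent.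

Key step: step 10

Assumption: methyl β-D-xylopyranoside (1) and 3-benzyloxy-4-methoxybenzaldehyde (10) are taken as purchased catalogue compounds; each is the simple glycoside or benzyl ether of its parent and could be made in one routine step.

## Route

Step 1
Reactants: 1 methyl β-D-xylopyranoside
Product: 2 methyl 2,3,4-tri-O-benzyl-β-D-xylopyranoside
Conditions: NaH, BnBr, Bu4NI (cat.), DMF, 0 °C to rt
Reagents that add atoms: benzyl bromide, BrCc1ccccc1
Why: Williamson etherification of the three secondary hydroxyls; the anomeric acetal is stable to base and no stereocentre is touched.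

Step 2
Reactants: 2 methyl 2,3,4-tri-O-benzyl-β-D-xylopyranoside
Product: 3 2,3,4-tri-O-benzyl-D-xylopyranose (anomeric mixture)
Conditions: AcOH, 2 M aq. HCl, 90 °C
Reagents that add atoms: water, O
Why: Acid hydrolysis of the methyl glycoside through the pyranosyl oxocarbenium ion; benzyl ethers are stable, and the anomeric mixture does not matter because C1 becomes sp2 in the next step.

Step 3
Reactants: 3 2,3,4-tri-O-benzyl-D-xylopyranose
Product: 4 (2R,3R,4S)-2,3,4-tris(benzyloxy)hex-5-en-1-ol
Conditions: Ph3PCH3Br, n-BuLi, THF, −20 °C to rt (excess ylide)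
Reagents that add atoms: methyltriphenylphosphonium bromide, C[P+](c1ccccc1)(c1ccccc1)c1ccccc1.[Br-]
Why: Wittig methylenation of the open-chain aldehyde in equilibrium with the lactol; the former ring oxygen is released as the primary hydroxyl, which differentiates the two chain ends.

Step 4
Reactants: 4 (2R,3R,4S)-2,3,4-tris(benzyloxy)hex-5-en-1-ol
Product: 6 (2S,3R,4S)-2,3,4-tris(benzyloxy)hex-5-enoic acid, via (2S,3R,4S)-2,3,4-tris(benzyloxy)hex-5-enal 5 (not isolated)
Conditions: TEMPO (cat.), PhI(OAc)2, MeCN/H2O, rt
Reagents that add atoms: water, O
Why: Oxoammonium-catalysed oxidation of the primary alcohol to the aldehyde 5, whose hydrate is oxidised on to the acid; the near-neutral medium should spare the terminal alkene and the α-stereocentre.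

Step 5
Reactants: 6 (2S,3R,4S)-2,3,4-tris(benzyloxy)hex-5-enoic acid
Product: 7 (2S,3R,4S)-2,3,4-tris(benzyloxy)-N-methoxy-N-methylhex-5-enamide
Conditions: MeNHOMe·HCl, EDC·HCl, HOBt, iPr2NEt, CH2Cl2, 0 °C to rt
Reagents that add atoms: N,O-dimethylhydroxylamine hydrochloride, CNOC.Cl
Why: Carbodiimide amide coupling (Weinreb amide formation); the weakly basic conditions should leave the α-benzyloxy stereocentre intact.

Step 6
Reactants: 7 (2S,3R,4S)-2,3,4-tris(benzyloxy)-N-methoxy-N-methylhex-5-enamide
Product: 9 2,3,4-tri-O-benzyl-aldehydo-D-xyluronic acid N-methoxy-N-methylamide [(2S,3R,4R)-2,3,4-tris(benzyloxy)-N-methoxy-N-methyl-5-oxopentanamide], via secondary ozonide 8 (not isolated)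
Conditions: O3, CH2Cl2, −78 °C (Sudan red 7B end point); PPh3, −78 °C to rt; used crude
Reagents that add atoms: ozone, [O-][O+]=O
Why: Ozonolysis of the terminal alkene with reductive cleavage of the ozonide 8; the indicator dye stops the reaction before the benzyl ethers are attacked, and the aldehyde is taken on at once to avoid epimerisation at its α-carbon.

Step 7
Reactants: 10 3-benzyloxy-4-methoxybenzaldehyde
Product: 11 (3-benzyloxy-4-methoxyphenyl)methanol
Conditions: NaBH4, MeOH, 0 °C
Reagents that add atoms: none
Why: Hydride reduction of an aryl aldehyde.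

Step 8
Reactants: 11 (3-benzyloxy-4-methoxyphenyl)methanol
Product: 12 2-benzyloxy-4-(bromomethyl)-1-methoxybenzene (3-benzyloxy-4-methoxybenzyl bromide)
Conditions: PBr3, Et2O, 0 °C; used without storage
Reagents that add atoms: phosphorus tribromide, BrP(Br)Br
Why: Conversion of an electron-rich benzylic alcohol to the bromide through its phosphite ester.

Step 9
Reactants: 13 acetylacetone (pentane-2,4-dione); 12 3-benzyloxy-4-methoxybenzyl bromide
Product: 15 6-(3-benzyloxy-4-methoxyphenyl)hexane-2,4-dione, via acetylacetone dianion dilithium salt 14 (not isolated)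
Conditions: 13 (excess), LiN(iPr)2 (2 equiv per 13), THF, 0 °C; 12, 0 °C; 1 M aq. HCl
Reagents that add atoms: none
Why: Alkylation of a β-diketone dianion (Hauser-type); the terminal carbanion of 14 is its most nucleophilic site, so the benzylic bromide is attacked by the methyl carbon and not by the central carbon or oxygen.

Step 10
Reactants: 15 6-(3-benzyloxy-4-methoxyphenyl)hexane-2,4-dione; 9 2,3,4-tri-O-benzyl-aldehydo-D-xyluronic acid N-methoxy-N-methylamide
Product: 19 1-[(3S,4R,5S,6S)-3,4,5-tris(benzyloxy)-2,6-dihydroxycyclohex-1-en-1-yl]-5-(3-benzyloxy-4-methoxyphenyl)pentane-1,3-dione (C8a-enol form of the 2-acyl-3-hydroxycyclohexanone), via dione dianion dilithium salt 16 (not isolated), via open-chain aldol adduct 17 (not isolated), via cyclic N-methoxy-N-methyl hemiaminal 18 (not isolated)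
Conditions: 15, LiN(iPr)2 (2.2 equiv), THF, −78 to 0 °C; 9, −78 °C; LiN(iPr)2 (2.2 equiv), −78 to −20 °C; AcOH, −78 °C; aqueous work-up
Reagents that add atoms: none
Why: Proposed new method: a one-pot aldol–Claisen [5+1] annulation on one carbon; the closest known reaction types are the terminal aldol addition and terminal Claisen acylation of β-diketone dianions and the acylation of ketone enolates by N-methoxy-N-methylamides, which have not been run in tandem in this way. Double deprotonation of 15 gives the dianion 16, whose terminal carbanion (the future C4a) adds at −78 °C to the aldehyde of 9, the more electrophilic of its two carbonyl groups, to give the lithium aldolate of 17 and the bond C4a–C5. The second charge of LiN(iPr)2 removes a proton from C4a again; other anion sites are unproductive and should interconvert by proton transfer through iPr2NH, and only the C4a carbanion can reach the amide carbonyl through a six-membered transition state, so the carbocycle closes by 6-exo-trig attack on C8a (bond C4a–C8a) and rests as the lithium chelate of 18 until the quench. The one new stereocentre, C5, is set in the intermolecular aldol by the neighbouring C6 benzyloxy group: without a chelating metal the nucleophile should approach anti to the C6–O bond (polar Felkin–Anh model), which gives the 5,6-anti adduct in the open chain and therefore C5–O cis to C6–O in the ring. C4a is not a stereocentre in 19 because the 2-acylcyclohexanone is enolised. Retro-aldol and E1cB loss of the C5 oxygen should be held back because that oxygen remains a lithium alkoxide, a poor leaving group, and over-reaction at C8a because 18 does not collapse before work-up. A wrong C5 epimer must not be corrected by oxidation and reduction at this stage, because a C5 ketone would make C5 and C8a equivalent through a mirror plane through C7 and C4a; it is handled by the reversible aldol described under the fallback.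

Step 11
Reactants: 19 1-[(3S,4R,5S,6S)-3,4,5-tris(benzyloxy)-2,6-dihydroxycyclohex-1-en-1-yl]-5-(3-benzyloxy-4-methoxyphenyl)pentane-1,3-dione
Product: 20 (5S,6S,7R,8S)-6,7,8-tris(benzyloxy)-2-[2-(3-benzyloxy-4-methoxyphenyl)ethyl]-5-hydroxy-5,6,7,8-tetrahydro-4H-chromen-4-one
Conditions: CF3CO2H, CH2Cl2, 0 °C to rt; aq. NaHCO3
Reagents that add atoms: none
Why: Acid-catalysed cyclodehydration of a 1,3,5-triketone to a 4-pyranone: the enol oxygen on C8a adds to the C2 carbonyl (6-exo-trig, bond O1–C2) and loss of water gives the aromatic pyranone; benzyl ethers are stable to the acid and no stereocentre is involved.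

Step 12
Reactants: 20 (5S,6S,7R,8S)-6,7,8-tris(benzyloxy)-2-[2-(3-benzyloxy-4-methoxyphenyl)ethyl]-5-hydroxy-5,6,7,8-tetrahydro-4H-chromen-4-one
Product: 21 (5S,6S,7R,8S)-5,6,7,8-tetrahydroxy-2-[2-(3-hydroxy-4-methoxyphenyl)ethyl]-5,6,7,8-tetrahydro-4H-chromen-4-one
Conditions: H2 (1 atm), 10% Pd/C, EtOAc/MeOH, rt, monitored closely
Reagents that add atoms: none
Why: Hydrogenolysis of the four O-benzyl groups; 4-pyranones and aryl methyl ethers are normally inert under these mild conditions, and the carbinol configurations are unchanged.

## Compound list

1 | methyl β-D-xylopyranoside | CO[C@H]1[C@H](O)[C@@H](O)[C@H](O)CO1 | starting material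
2 | methyl 2,3,4-tri-O-benzyl-β-D-xylopyranoside | CO[C@H]1[C@H](OCc2ccccc2)[C@@H](OCc2ccccc2)[C@H](OCc2ccccc2)CO1 | intermediate
3 | 2,3,4-tri-O-benzyl-D-xylopyranose (anomeric mixture) | OC1[C@H](OCc2ccccc2)[C@@H](OCc2ccccc2)[C@H](OCc2ccccc2)CO1 | intermediate
4 | (2R,3R,4S)-2,3,4-tris(benzyloxy)hex-5-en-1-ol | C=C[C@H](OCc1ccccc1)[C@@H](OCc1ccccc1)[C@H](OCc1ccccc1)CO | intermediate
5 | (2S,3R,4S)-2,3,4-tris(benzyloxy)hex-5-enal | C=C[C@H](OCc1ccccc1)[C@@H](OCc1ccccc1)[C@H](OCc1ccccc1)C=O | intermediate
6 | (2S,3R,4S)-2,3,4-tris(benzyloxy)hex-5-enoic acid | C=C[C@H](OCc1ccccc1)[C@@H](OCc1ccccc1)[C@H](OCc1ccccc1)C(=O)O | intermediate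
7 | (2S,3R,4S)-2,3,4-tris(benzyloxy)-N-methoxy-N-methylhex-5-enamide | C=C[C@H](OCc1ccccc1)[C@@H](OCc1ccccc1)[C@H](OCc1ccccc1)C(=O)N(C)OC | intermediate
8 | secondary ozonide of 7 (3-substituted 1,2,4-trioxolane, ring carbon unassigned) | CON(C)C(=O)[C@@H](OCc1ccccc1)[C@H](OCc1ccccc1)[C@@H](OCc1ccccc1)C1OCOO1 | intermediate
9 | 2,3,4-tri-O-benzyl-aldehydo-D-xyluronic acid N-methoxy-N-methylamide, (2S,3R,4R)-2,3,4-tris(benzyloxy)-N-methoxy-N-methyl-5-oxopentanamide | CON(C)C(=O)[C@@H](OCc1ccccc1)[C@H](OCc1ccccc1)[C@@H](OCc1ccccc1)C=O | intermediate
10 | 3-benzyloxy-4-methoxybenzaldehyde | COc1ccc(C=O)cc1OCc1ccccc1 | starting material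
11 | (3-benzyloxy-4-methoxyphenyl)methanol | COc1ccc(CO)cc1OCc1ccccc1 | intermediate
12 | 2-benzyloxy-4-(bromomethyl)-1-methoxybenzene | COc1ccc(CBr)cc1OCc1ccccc1 | intermediate
13 | acetylacetone (pentane-2,4-dione) | CC(=O)CC(C)=O | starting material
14 | dilithium salt of the acetylacetone dianion (C1 and C3 deprotonated) | [Li+].[Li+].[CH2-]C(=O)[CH-]C(C)=O | intermediate
15 | 6-(3-benzyloxy-4-methoxyphenyl)hexane-2,4-dione | CC(=O)CC(=O)CCc1ccc(OC)c(OCc2ccccc2)c1 | intermediate
16 | dilithium salt of the dianion of 15 (C1 and C3 deprotonated) | [Li+].[Li+].[CH2-]C(=O)[CH-]C(=O)CCc1ccc(OC)c(OCc2ccccc2)c1 | intermediate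
17 | (2S,3R,4S,5S)-2,3,4-tris(benzyloxy)-11-(3-benzyloxy-4-methoxyphenyl)-5-hydroxy-N-methoxy-N-methyl-7,9-dioxoundecanamide (formed as its lithium aldolate) | CON(C)C(=O)[C@@H](OCc1ccccc1)[C@H](OCc1ccccc1)[C@@H](OCc1ccccc1)[C@@H](O)CC(=O)CC(=O)CCc1ccc(OC)c(OCc2ccccc2)c1 | intermediate
18 | cyclic hemiaminal from C4a–C8a closure: the carbocycle with hydroxyl and N-methoxy-N-methylamino on C8a, hydroxyl on C5, the acyl chain on C4a (formed as its lithium chelate; C4a and C8a unassigned) | COc1ccc(CCC(=O)CC(=O)C2[C@H](O)[C@H](OCc3ccccc3)[C@@H](OCc3ccccc3)[C@H](OCc3ccccc3)C2(O)N(C)OC)cc1OCc1ccccc1 | intermediate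
19 | 1-[(3S,4R,5S,6S)-3,4,5-tris(benzyloxy)-2,6-dihydroxycyclohex-1-en-1-yl]-5-(3-benzyloxy-4-methoxyphenyl)pentane-1,3-dione | COc1ccc(CCC(=O)CC(=O)C2=C(O)[C@@H](OCc3ccccc3)[C@H](OCc3ccccc3)[C@@H](OCc3ccccc3)[C@H]2O)cc1OCc1ccccc1 | intermediate
20 | (5S,6S,7R,8S)-6,7,8-tris(benzyloxy)-2-[2-(3-benzyloxy-4-methoxyphenyl)ethyl]-5-hydroxy-5,6,7,8-tetrahydro-4H-chromen-4-one | COc1ccc(CCc2cc(=O)c3c(o2)[C@@H](OCc2ccccc2)[C@H](OCc2ccccc2)[C@@H](OCc2ccccc2)[C@H]3O)cc1OCc1ccccc1 | intermediate
21 | (5S,6S,7R,8S)-5,6,7,8-tetrahydroxy-2-[2-(3-hydroxy-4-methoxyphenyl)ethyl]-5,6,7,8-tetrahydro-4H-chromen-4-one | COc1ccc(CCc2cc(=O)c3c(o2)[C@@H](O)[C@H](O)[C@@H](O)[C@H]3O)cc1O | target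

## Step count and least certain steps

Total: 12 steps. Longest linear sequence: 9 steps (steps 1 to 6, then 10, 11 and 12, from 1 to 21); the arene branch contributes steps 7 to 9.

**Step 10 (key step, proposed new method).** Three things may go wrong.
- The second deprotonation may not deliver the C4a carbanion fast enough. The aldolate would then revert by retro-aldol on warming, or its C5 alkoxide would lactonise onto the amide before the carbocycle closes.
- The first deprotonation of 15 could partly occur at the methylene next to the aryl-ethyl group instead of the methyl group.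
- The facial selectivity at C5 may be poor: lithium can chelate the C6 oxygen, and the C7 benzyloxy group is syn to the C6 one, so 1,2- and 1,3-induction need not reinforce each other.

The fallback uses known reaction types and reverses the order of the two bond formations. It sets out from 9 and returns at 19.
- The aldehyde of 9 would be protected with propane-1,3-dithiol and BF3·OEt2 as (2S,3S,4R)-2,3,4-tris(benzyloxy)-4-(1,3-dithian-2-yl)-N-methoxy-N-methylbutanamide F1.
- The amide of F1 would then acylate the terminal carbon of the dianion 16 (two equivalents, a terminal Claisen acylation of a β-diketone dianion) to give the triketone (8S,9S,10R)-8,9,10-tris(benzyloxy)-1-(3-benzyloxy-4-methoxyphenyl)-10-(1,3-dithian-2-yl)decane-3,5,7-trione F2.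
- Removal of the dithiane with Hg(ClO4)2 and CaCO3 in aqueous THF would release (2R,3R,4S)-2,3,4-tris(benzyloxy)-11-(3-benzyloxy-4-methoxyphenyl)-5,7,9-trioxoundecanal F3.
- In F3, C4a is a doubly activated methylene between the C4 and C8a carbonyls. It should add to the C5 aldehyde under a trace of Et3N in an intramolecular aldol, which is the only six-membered closure open to F3, and give 19.

This closure is reversible, so C5 is set under thermodynamic control. The cis isomer is expected to be favoured because its C5 hydroxyl sits pseudo-axial, away from the C4 acyl group, and can hydrogen-bond to it. F3 is also the retro-aldol product of 19, so a C5-epimeric sample of 19 from the main route should equilibrate through F3 under the same mild base.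

**Step 11.** Under acid, the β-hydroxy-β-diketone 19 may lose water across C4a–C5, followed by loss of benzyl alcohol and aromatisation. The C5 hydroxyl may also add to the C2 carbonyl in place of the C8a enol oxygen and lead to a dihydropyranone. The fallback sets out from 19 and returns at 20.
- The C5 hydroxyl would be capped first (Et3SiCl, imidazole, DMF; enol silyl ethers cleaved on work-up) to give the C5 O-triethylsilyl ether of 19 F4.
- The pyranone would be closed without acid by the dehydrative PPh3/CCl4 protocol used for sensitive triketones, giving the C5 O-triethylsilyl ether of 20 F5.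
- HF·pyridine would then return 20.

**Step 12.** Over-reduction may occur: hydrogenolysis of the allylic C5–O or C8–O bond, or saturation of the C2=C3 bond of the pyranone, once the benzyl groups are gone. The fallback sets out from 20 and returns at 21. It replaces hydrogen by Lewis-acid debenzylation with BCl3 and pentamethylbenzene as cation scavenger in CH2Cl2 at −78 °C, which should leave the aryl methyl ether and all C–O bonds of the carbocycle intact. No new compound is formed on the way (F0).

**Step 6.** Ozone may oxidise benzyl ethers to benzoates if the end point is missed, and the α-benzyloxy aldehyde may epimerise at C6 during work-up. The fallback sets out from 7 and returns at 9.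
- The alkene would be dihydroxylated (OsO4 cat., N-methylmorpholine N-oxide, acetone/H2O) to the diol (2S,3R,4S)-2,3,4-tris(benzyloxy)-5,6-dihydroxy-N-methoxy-N-methylhexanamide F6, as a mixture of C5 epimers that does not matter.
- F6 would be cleaved with NaIO4 in buffered aqueous THF to 9.

## Further compounds

F1 | step 10 | (2S,3S,4R)-2,3,4-tris(benzyloxy)-4-(1,3-dithian-2-yl)-N-methoxy-N-methylbutanamide | CON(C)C(=O)[C@@H](OCc1ccccc1)[C@H](OCc1ccccc1)[C@@H](OCc1ccccc1)C1SCCCS1
F2 | step 10 | (8S,9S,10R)-8,9,10-tris(benzyloxy)-1-(3-benzyloxy-4-methoxyphenyl)-10-(1,3-dithian-2-yl)decane-3,5,7-trione | COc1ccc(CCC(=O)CC(=O)CC(=O)[C@@H](OCc2ccccc2)[C@H](OCc2ccccc2)[C@@H](OCc2ccccc2)C2SCCCS2)cc1OCc1ccccc1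
F3 | step 10 | (2R,3R,4S)-2,3,4-tris(benzyloxy)-11-(3-benzyloxy-4-methoxyphenyl)-5,7,9-trioxoundecanal | COc1ccc(CCC(=O)CC(=O)CC(=O)[C@@H](OCc2ccccc2)[C@H](OCc2ccccc2)[C@@H](OCc2ccccc2)C=O)cc1OCc1ccccc1
F4 | step 11 | C5 O-triethylsilyl ether of 19 | COc1ccc(CCC(=O)CC(=O)C2=C(O)[C@@H](OCc3ccccc3)[C@H](OCc3ccccc3)[C@@H](OCc3ccccc3)[C@H]2O[Si](CC)(CC)CC)cc1OCc1ccccc1
F5 | step 11 | C5 O-triethylsilyl ether of 20 | COc1ccc(CCc2cc(=O)c3c(o2)[C@@H](OCc2ccccc2)[C@H](OCc2ccccc2)[C@@H](OCc2ccccc2)[C@H]3O[Si](CC)(CC)CC)cc1OCc1ccccc1
F0 | step 12 | none | none
F6 | step 6 | (2S,3R,4S)-2,3,4-tris(benzyloxy)-5,6-dihydroxy-N-methoxy-N-methylhexanamide (both C5 epimers) | CON(C)C(=O)[C@@H](OCc1ccccc1)[C@H](OCc1ccccc1)[C@@H](OCc1ccccc1)C(O)CO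
A1 | alternative 1 | methyl 2,3,4-tri-O-benzyl-6-deoxy-α-D-xylo-hex-5-enopyranoside | CO[C@@H]1[C@H](OCc2ccccc2)[C@@H](OCc2ccccc2)[C@H](OCc2ccccc2)C(=C)O1
A2 | alternative 1 | (2S,3R,4S,5S)-2,3,4-tris(benzyloxy)-5-hydroxycyclohexan-1-one | O=C1[C@@H](OCc2ccccc2)[C@H](OCc2ccccc2)[C@@H](OCc2ccccc2)[C@@H](O)C1
A3 | alternative 2 | (2R,3S,4S)-2,3,4-tris(benzyloxy)-6-nitrohexanal | [O-][N+](=O)CC[C@H](OCc1ccccc1)[C@H](OCc1ccccc1)[C@@H](OCc1ccccc1)C=O
A4 | alternative 2 | (1R,2S,3S,4S,6S)-2,3,4-tris(benzyloxy)-6-nitrocyclohexan-1-ol | [O-][N+](=O)[C@@H]1[C@@H](O)[C@H](OCc2ccccc2)[C@@H](OCc2ccccc2)[C@@H](OCc2ccccc2)C1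
A5 | alternative 3 | kojic acid, 5-hydroxy-2-(hydroxymethyl)-4H-pyran-4-one | OCc1cc(=O)c(O)co1
A6 | alternative 3 | 2-[(1S,2R)-1,2-bis(benzyloxy)but-3-en-1-yl]-6-[2-(3-benzyloxy-4-methoxyphenyl)ethyl]-3-ethenyl-4H-pyran-4-one | COc1ccc(CCc2cc(=O)c(C=C)c(o2)[C@@H](OCc2ccccc2)[C@H](OCc2ccccc2)C=C)cc1OCc1ccccc1
A7 | alternative 3 | (7R,8S)-7,8-bis(benzyloxy)-2-[2-(3-benzyloxy-4-methoxyphenyl)ethyl]-7,8-dihydro-4H-chromen-4-one | COc1ccc(CCc2cc(=O)c3c(o2)[C@@H](OCc2ccccc2)[C@H](OCc2ccccc2)C=C3)cc1OCc1ccccc1
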